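(Readings and results stem from a simulated flask on assumed constants; scatter was added.)

In the first minute both earlier flasks linked fast, spring reaching 57.3% of the Z charged as X and dawn 45.9%, but by 3.00 min dawn stood near 46.5% while spring was still climbing to 66.8%, so I asked first what J takes away.

| flask | Z | G | J | remark | time |
|---|---|---|---|---|---|
| spring | 5 mM | 4.9 mM | 1 mM | run made earlier |  |
| dawn | 5 mM | 4.9 mM | 2.9 mM | run made earlier |  |
| blue | 5.0 mM | 4.90 mM | 2.50 mM |  | 3.0 min |
| grey | 5.0 mM | 4.90 mM | 0.800 mM |  | 3.0 min |

| run | time / min | X / % | Z / % |
|---|---|---|---|
| spring | 0.200 | 33.9 | 64.4 |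
| spring | 0.667 | 54.8 | 45.1 |
| spring | 1.00 | 57.3 | 43.7 |
| spring | 1.50 | 60.1 | 39.1 |
| spring | 2.50 | 64.5 | 37.9 |
| spring | 3.00 | 66.8 | 34.5 |
| dawn | 0.250 | 34.9 | 64.8 |
| dawn | 0.417 | 41.0 | 57.4 |
| dawn | 0.667 | 45.3 | 55.5 |
| dawn | 1.00 | 45.9 | 54.1 |
| dawn | 2.00 | 47.8 | 53.3 |
| dawn | 3.00 | 46.5 | 52.7 |

(standard deviation of a reading: 1 percentage point)

1. which of the two ends with the longer chains by the average number of monomer units in a chain (unreacted monomers counted as chains of one) ("neither" if they lie within 10%) (blue / grey / neither)
2. average number of monomer units in a chain (unreacted monomers counted as chains of one) at the end, blue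
3. average number of monomer units in a chain (unreacted monomers counted as chains of one) at the end, grey

- each molecule carries two end groups: a chain counts once for every two ends that are left, dead ends included; the units are half of the end groups of the two monomers charged
- the analysis behind the earlier runs scatters by 1 percentage point, standard deviation
- on the list of suspects stand: Z + G <-> X + D; D -> E; G + J -> Q

Each link uses two ends and two ends make a chain, so the average length is the ends charged over the ends charged less twice the links, and the question became how many links each flask makes. Each J that caps a G takes that G from linking, so I subtracted the J charged from the G charged, a limiting-reagent sum with J served first, which gave 4.10 mM for grey and 2.40 mM for blue; I called this spare G.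

Did it bind in the earlier runs? Dawn had 2.00 mM of spare G and read 2.33 mM of links, an excess of 0.325 mM that I read as J which had capped no G, while spring read 3.34 mM, below its spare G of 3.90 mM, so spring's links stood short of that limit at its last reading.

Blue's spare G lies below spring's links, so I put blue with dawn, at a length between 1.94 and 2.22. Grey's lies above them, so I put grey with spring, at 3.07.

The forecast named grey, with 2.13 for blue, inside my range, and 3.2 for grey, a little above mine, saying “Grey behaves like spring with slightly more free G”.

The flasks gave 2.06 for blue and 3.14 for grey, so grey ended longer and the forecast held.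

    Z + G ⇌ X + D (K = 2.51, k = 10.3 /M/s)
    D → E (k = 0.0109 /s)
    G + J → Q (k = 14.3 /M/s)

The gap came from the difference in concentration of J: grey with J made equal to blue's gave 2.06 against 3.14. At 3.00 min grey still held 15% of its G and its links stood at 3.37 mM, below spare G. Left to 30.0 min, grey reached 4.10 mM, level with spare G, and the length rule on spare G gives 5.82, against the flask's 5.80. A neighbour, grey with 12 mM of Z, held 4.13 mM of links at 3.00 min, and the same rule gives 1.94 against its simulated 1.96.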